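**Plan**
- Retrosynthesis: the C4 ketone and the 7-OH are masked (dithiane, MOM ether); then O1–C8a and C8–C1'' (prenyl CH2) are cut together; then C3–C4 is cut between a lithiated aryl dithiane and an aryl oxirane.
- Enabling feature: C8a (bearing O1) and C8 (bearing the prenyl group) are neighbouring carbons of ring A, and C8 lies between C8a and the oxygenated C7. A C8–C8a aryne flanked by the C7 alkoxy group is therefore polarised to take oxygen at C8a and a carbon electrophile at C8.
- Forward order: the pyran ring of the chromene (on ring B) is built first on 4-hydroxyacetophenone; its acetyl group becomes an (R)-oxirane; the dithiane anion joins the two aryl halves at C3–C4; ring C closes in the aryne step; the C4 ketone and 7-OH are freed last.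
- Stereochemistry: the only stereocentre, C2, is set by asymmetric transfer hydrogenation of the α-chloroketone with an (S,S)-TsDPEN catalyst. It is carried through the oxirane, and its C–O bond is never broken afterwards.

Key step: step 9

Remark: flavanone numbering is used (O1, C2, C3, C4, C4a, C5 to C8, C8a; C1'' is the prenyl CH2); the descriptor at C2 read from the SMILES is S, and 6-bromo-2,2-dimethyl-2H-chromene, needed only in one fallback, is assumed to be purchasable.

**Route**

Step 1
Reactants: 1 4-hydroxyacetophenone; 2 3-chloro-3-methylbut-1-yne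
Product: 3 1-{4-[(2-methylbut-3-yn-2-yl)oxy]phenyl}ethanone
Conditions: K2CO3, KI (cat.), CuI (cat.), acetone, reflux
Reagents that add atoms: none
Why: Williamson-type O-alkylation of the phenoxide by the tertiary propargylic chloride (copper-assisted propargylic substitution) is the standard entry to aryl 1,1-dimethylpropargyl ethers, and the para-acetyl phenol is acidic enough for K2CO3.

Step 2
Reactants: 3 1-{4-[(2-methylbut-3-yn-2-yl)oxy]phenyl}ethanone
Product: 4 1-(2,2-dimethyl-2H-chromen-6-yl)ethanone
Conditions: N,N-diethylaniline, 190 °C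
Reagents that add atoms: none
Why: Thermal aryl propargyl ether Claisen rearrangement, followed in the same pot by 1,5-hydrogen shift and oxa-6π electrocyclisation, should give the 2,2-dimethyl-2H-chromene as one isomer because the para position is blocked and the two ortho positions are equivalent.

Step 3
Reactants: 4 1-(2,2-dimethyl-2H-chromen-6-yl)ethanone
Product: 6 2-chloro-1-(2,2-dimethyl-2H-chromen-6-yl)ethanone, via trimethylsilyl enol ether 5 (not isolated)
Conditions: LiN(SiMe3)2, Me3SiCl, THF, −78 °C; then NCS (1.0 equiv), THF, 0 °C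
Reagents that add atoms: chlorotrimethylsilane, C[Si](C)(C)Cl (silyl group of intermediate 5 only); N-chlorosuccinimide, O=C1CCC(=O)N1Cl
Why: Electrophilic α-chlorination of a silyl enol ether places chlorine only on the former methyl carbon, because the enol ether is far more nucleophilic than the chromene double bond and one equivalent of NCS avoids over-chlorination.

Step 4
Reactants: 6 2-chloro-1-(2,2-dimethyl-2H-chromen-6-yl)ethanone
Product: 7 (R)-2-chloro-1-(2,2-dimethyl-2H-chromen-6-yl)ethanol
Conditions: Cp*RhCl[(S,S)-TsDPEN] (cat.), HCO2H/Et3N (5:2), EtOAc, rt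
Reagents that add atoms: none
Why: Noyori-type asymmetric transfer hydrogenation of an aryl chloromethyl ketone: the (S,S)-TsDPEN catalyst delivers hydride to the face that gives the (S)-1-arylethanol arrangement, which is named R here because CH2Cl outranks aryl, and neither the C–Cl bond nor the chromene alkene is reduced.

Step 5
Reactants: 7 (R)-2-chloro-1-(2,2-dimethyl-2H-chromen-6-yl)ethanol
Product: 8 (R)-2,2-dimethyl-6-(oxiran-2-yl)-2H-chromene
Conditions: 2 M aq. NaOH, i-PrOH, 0 °C to rt
Reagents that add atoms: none
Why: Intramolecular Williamson etherification (3-exo-tet) of the chlorohydrin alkoxide displaces chloride at the primary carbon, so the carbinol stereocentre is untouched and remains R.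

Step 6
Reactants: 9 2-fluoro-4-hydroxybenzaldehyde; 10 propane-1,3-dithiol
Product: 11 4-(1,3-dithian-2-yl)-3-fluorophenol
Conditions: BF3·OEt2 (cat.), CH2Cl2, 0 °C to rt
Reagents that add atoms: none
Why: Lewis-acid-catalysed dithioacetalisation of an aryl aldehyde is reliable, and it is placed before MOM protection because a MOM ether would not survive thiol/BF3 conditions.

Step 7
Reactants: 11 4-(1,3-dithian-2-yl)-3-fluorophenol
Product: 12 2-[2-fluoro-4-(methoxymethoxy)phenyl]-1,3-dithiane
Conditions: NaH, MOMCl, THF/DMF, 0 °C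
Reagents that add atoms: chloromethyl methyl ether (MOMCl), COCCl
Why: Williamson-type O-alkylation of the sodium phenoxide by MOMCl is selective because the dithiane C2–H is not acidic enough for NaH at 0 °C and the phenoxide is far more nucleophilic than the thioether sulfurs.

Step 8
Reactants: 12 2-[2-fluoro-4-(methoxymethoxy)phenyl]-1,3-dithiane; 8 (R)-2,2-dimethyl-6-(oxiran-2-yl)-2H-chromene
Product: 14 (S)-1-(2,2-dimethyl-2H-chromen-6-yl)-2-{2-[2-fluoro-4-(methoxymethoxy)phenyl]-1,3-dithian-2-yl}ethanol, via 2-lithio-1,3-dithiane 13 (not isolated)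
Conditions: n-BuLi (1.0 equiv), THF, −78 °C; then 8, DMPU, −78 to 0 °C; then H2O
Reagents that add atoms: n-butyllithium, [Li]CCCC (lithium of intermediate 13 only)
Why: Corey–Seebach umpolung: n-BuLi removes the benzylic, doubly sulfur-stabilised C2–H of the dithiane (the most acidic site; at −78 °C any ortho-fluoroaryllithium formed in competition does not yet lose LiF and can pass its charge to the dithiane carbon), and the carbanion opens the oxirane by SN2 attack at the terminal CH2, forming C3–C4 without touching the C–O stereocentre, so (R)-8 gives (S)-14 with only a change of descriptor.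

Step 9
Reactants: 14 (S)-1-(2,2-dimethyl-2H-chromen-6-yl)-2-{2-[2-fluoro-4-(methoxymethoxy)phenyl]-1,3-dithian-2-yl}ethanol; 15 prenyl bromide (1-bromo-3-methylbut-2-ene)
Product: 20 (S)-2-(2,2-dimethyl-2H-chromen-6-yl)-7-(methoxymethoxy)-8-(3-methylbut-2-en-1-yl)spiro[chromane-4,2'-[1,3]dithiane], via C8-lithiated lithium alkoxide 16 (not isolated), via aryne lithium alkoxide 17 (not isolated), via 8-lithiochroman dithiane 18 (not isolated), via 8-cupriochroman dithiane 19 (not isolated)
Conditions: s-BuLi (2.2 equiv), THF (0.02 M), −78 °C, then −20 °C; CuBr·SMe2, −40 °C; then 15, −40 °C to rt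
Reagents that add atoms: sec-butyllithium, [Li]C(C)CC (lithium of intermediates 16 to 18 only); CuBr·SMe2, Br[Cu].CSC (copper of intermediate 19 only)
Why: Proposed new method: s-BuLi removes the hydroxyl proton and then the ring proton between fluorine and the MOM ether (C8, the only position flanked by two ortho directors); the ortho-fluoroaryllithium 16 loses LiF on warming to give the C8–C8a aryne 17; the tethered lithium alkoxide adds in the plane of the aryne at C8a; and the C8 aryllithium 18 is moved to copper (19) and alkylated at the primary carbon of prenyl bromide. The closest known reaction types are the anionic aryne cyclisation of ortho-fluoroaryl substrates carrying a tethered carbanion or nitrogen anion with electrophile capture of the new aryllithium, and the base-induced intramolecular addition of alkoxides to arynes that gives chromans; combining an alkoxide nucleophile with prenyl capture in one pot is the extension. Ring C closes by 6-exo-dig attack of O1 on C8a, the only aryne carbon the three-atom tether can reach. No stereocentre is formed, and since the C2–O bond is not broken the S configuration of 14 is carried into 20. The step needs a single aryne (fluoride is the only leaving group and H8 the most acidic ring proton), oxygen attack at C8a with the carbanion left at C8 (tether length and the inductively withdrawing C7 oxygen next to the aryne agree), and prenyl transfer at the CH2 terminus (copper-mediated substitution at the unhindered primary carbon, the other allyl terminus being fully substituted). The fully substituted dithiane carbon leaves no acidic proton near C4 to quench the C8 anion, and its gem-disubstitution favours ring closure.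

Step 10
Reactants: 20 (S)-2-(2,2-dimethyl-2H-chromen-6-yl)-7-(methoxymethoxy)-8-(3-methylbut-2-en-1-yl)spiro[chromane-4,2'-[1,3]dithiane]
Product: 21 (S)-2-(2,2-dimethyl-2H-chromen-6-yl)-7-(methoxymethoxy)-8-(3-methylbut-2-en-1-yl)chroman-4-one
Conditions: MeI, CaCO3, MeCN/H2O (9:1), 45 °C
Reagents that add atoms: water, O
Why: Alkylative hydrolysis of the dithiane: S-methylation turns sulfur into a leaving group and the thionium ion, stabilised by O1 and the C7 oxygen, is trapped by water, while MeI and the CaCO3 buffer leave the prenyl and chromene alkenes, the MOM ether (which also prevents O-methylation of the phenol) and C2 untouched.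

Step 11
Reactants: 21 (S)-2-(2,2-dimethyl-2H-chromen-6-yl)-7-(methoxymethoxy)-8-(3-methylbut-2-en-1-yl)chroman-4-one
Product: 22 (S)-7-hydroxy-2-(2,2-dimethyl-2H-chromen-6-yl)-8-(3-methylbut-2-en-1-yl)chroman-4-one (CNP0156801.1)
Conditions: 3 M aq. HCl, MeOH, 45 °C
Reagents that add atoms: none
Why: Acid-catalysed acetal exchange of the aryl MOM ether with methanol frees the 7-OH under conditions routinely used for ortho-prenylated MOM-protected flavanones, and the mild temperature is chosen so that the prenyl group, the chromene and the C2–O1 bond should stay intact.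

**Compound list**
1 | 4-hydroxyacetophenone | CC(=O)c1ccc(O)cc1 | starting material
2 | 3-chloro-3-methylbut-1-yne | C#CC(C)(C)Cl | starting material
3 | 1-{4-[(2-methylbut-3-yn-2-yl)oxy]phenyl}ethanone | CC(=O)c1ccc(OC(C)(C)C#C)cc1 | intermediate
4 | 1-(2,2-dimethyl-2H-chromen-6-yl)ethanone | CC(=O)c1ccc2c(c1)C=CC(C)(C)O2 | intermediate
5 | {[1-(2,2-dimethyl-2H-chromen-6-yl)ethenyl]oxy}trimethylsilane | C=C(O[Si](C)(C)C)c1ccc2c(c1)C=CC(C)(C)O2 | intermediate
6 | 2-chloro-1-(2,2-dimethyl-2H-chromen-6-yl)ethanone | O=C(CCl)c1ccc2c(c1)C=CC(C)(C)O2 | intermediate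
7 | (R)-2-chloro-1-(2,2-dimethyl-2H-chromen-6-yl)ethanol | O[C@H](c1ccc2c(c1)C=CC(C)(C)O2)CCl | intermediate
8 | (R)-2,2-dimethyl-6-(oxiran-2-yl)-2H-chromene | C1O[C@@H]1c1ccc2c(c1)C=CC(C)(C)O2 | intermediate
9 | 2-fluoro-4-hydroxybenzaldehyde | O=Cc1ccc(O)cc1F | starting material
10 | propane-1,3-dithiol | SCCCS | starting material
11 | 4-(1,3-dithian-2-yl)-3-fluorophenol | Oc1ccc(C2SCCCS2)c(F)c1 | intermediate
12 | 2-[2-fluoro-4-(methoxymethoxy)phenyl]-1,3-dithiane | COCOc1ccc(C2SCCCS2)c(F)c1 | intermediate
13 | 2-[2-fluoro-4-(methoxymethoxy)phenyl]-2-lithio-1,3-dithiane | [Li]C1(SCCCS1)c1ccc(OCOC)cc1F | intermediate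
14 | (S)-1-(2,2-dimethyl-2H-chromen-6-yl)-2-{2-[2-fluoro-4-(methoxymethoxy)phenyl]-1,3-dithian-2-yl}ethanol | O[C@H](c1ccc2c(c1)C=CC(C)(C)O2)CC1(SCCCS1)c1ccc(OCOC)cc1F | intermediate
15 | prenyl bromide (1-bromo-3-methylbut-2-ene) | CC(C)=CCBr | starting material
16 | lithium (S)-1-(2,2-dimethyl-2H-chromen-6-yl)-2-{2-[2-fluoro-3-lithio-4-(methoxymethoxy)phenyl]-1,3-dithian-2-yl}ethoxide | [Li]O[C@H](c1ccc2c(c1)C=CC(C)(C)O2)CC1(SCCCS1)c1ccc(OCOC)c([Li])c1F | intermediate
17 | lithium (S)-1-(2,2-dimethyl-2H-chromen-6-yl)-2-{2-[4-(methoxymethoxy)-2,3-didehydrophenyl]-1,3-dithian-2-yl}ethoxide (C8–C8a aryne) | [Li]O[C@H](c1ccc2c(c1)C=CC(C)(C)O2)CC1(SCCCS1)C1=CC=C(OCOC)C#C1 | intermediate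
18 | (S)-2-(2,2-dimethyl-2H-chromen-6-yl)-8-lithio-7-(methoxymethoxy)spiro[chromane-4,2'-[1,3]dithiane] | [Li]c1c(OCOC)ccc2c1O[C@H](c1ccc3c(c1)C=CC(C)(C)O3)CC21SCCCS1 | intermediate
19 | (S)-8-cuprio-2-(2,2-dimethyl-2H-chromen-6-yl)-7-(methoxymethoxy)spiro[chromane-4,2'-[1,3]dithiane] (arylcopper) | [Cu]c1c(OCOC)ccc2c1O[C@H](c1ccc3c(c1)C=CC(C)(C)O3)CC21SCCCS1 | intermediate
20 | (S)-2-(2,2-dimethyl-2H-chromen-6-yl)-7-(methoxymethoxy)-8-(3-methylbut-2-en-1-yl)spiro[chromane-4,2'-[1,3]dithiane] | CC(C)=CCc1c(OCOC)ccc2c1O[C@H](c1ccc3c(c1)C=CC(C)(C)O3)CC21SCCCS1 | intermediate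
21 | (S)-2-(2,2-dimethyl-2H-chromen-6-yl)-7-(methoxymethoxy)-8-(3-methylbut-2-en-1-yl)chroman-4-one | CC(C)=CCc1c(OCOC)ccc2c1O[C@H](c1ccc3c(c1)C=CC(C)(C)O3)CC2=O | intermediate
22 | (S)-7-hydroxy-2-(2,2-dimethyl-2H-chromen-6-yl)-8-(3-methylbut-2-en-1-yl)chroman-4-one | CC(C)=CCc1c(O)ccc2c1O[C@H](c1ccc3c(c1)C=CC(C)(C)O3)CC2=O | target

**Step count and risks**

Total steps: 11. Longest linear sequence: 9 (steps 1 to 5, then 8 to 11).

Steps most likely to fail:

1. Step 9 (the proposed new method). The aryne may be consumed intermolecularly, by s-BuLi or by a second aryllithium, before the lithium alkoxide closes ring C. The styrene-type double bond of the chromene may undergo carbolithiation. The prenyl group may also be transferred through its tertiary terminus. Fallback with known chemistry, setting out from 14 and returning at 20: the two bonds are made in separate operations. Intramolecular nucleophilic aromatic substitution of fluoride by the sodium alkoxide (NaH, DMF, 90 °C) should close ring C without an aryne and give (S)-2-(2,2-dimethyl-2H-chromen-6-yl)-7-(methoxymethoxy)spiro[chromane-4,2'-[1,3]dithiane] F1. Directed ortho-lithiation of F1 between O1 and the MOM ether (n-BuLi, THF, 0 °C) then gives the same aryllithium 18, which after CuBr·SMe2 and prenyl bromide 15 joins the route at 20.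

2. Step 8. The electron-rich aryl oxirane may be attacked at its benzylic carbon or rearrange under lithium ion assistance, and ring lithiation next to fluorine may compete with dithiane deprotonation. Fallback, setting out from 12 and returning at 14: the stereocentre is set after the C–C bonds instead of being carried in the oxirane.
   - Lithiated dithiane 13 opens ethylene oxide, which has no benzylic position, to give 2-{2-[2-fluoro-4-(methoxymethoxy)phenyl]-1,3-dithian-2-yl}ethanol F2.
   - Parikh–Doering oxidation (SO3·pyridine, DMSO, i-Pr2NEt) gives {2-[2-fluoro-4-(methoxymethoxy)phenyl]-1,3-dithian-2-yl}acetaldehyde F3.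
   - Addition of (2,2-dimethyl-2H-chromen-6-yl)magnesium bromide F4 (from 6-bromo-2,2-dimethyl-2H-chromene and Mg, THF) gives racemic 1-(2,2-dimethyl-2H-chromen-6-yl)-2-{2-[2-fluoro-4-(methoxymethoxy)phenyl]-1,3-dithian-2-yl}ethanol F5.
   - MnO2 in CH2Cl2 oxidises the benzylic alcohol to 1-(2,2-dimethyl-2H-chromen-6-yl)-2-{2-[2-fluoro-4-(methoxymethoxy)phenyl]-1,3-dithian-2-yl}ethanone F6.
   - Asymmetric transfer hydrogenation of this aryl ketone with the (S,S)-TsDPEN catalyst of step 4 (HCO2H/Et3N) should give (S)-14, in the same facial sense as in step 4.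

3. Step 11. Under protic acid the freed 7-OH may add to the C8 prenyl double bond (dihydropyran formation). The p-alkoxybenzylic C2–O1 bond may ionise with erosion of configuration. Methanol may add to the chromene double bond. Fallback, setting out from 21 and returning at 22: the MOM ether is exchanged for a silyl ether without Brønsted acid. TMSOTf and 2,2'-bipyridyl in MeCN at 0 °C should convert the aryl MOM ether into (S)-2-(2,2-dimethyl-2H-chromen-6-yl)-8-(3-methylbut-2-en-1-yl)-7-[(trimethylsilyl)oxy]chroman-4-one F7, which is hydrolysed to 22 by water at neutral pH during work-up.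

**Further compounds**
F1 | step 9 | (S)-2-(2,2-dimethyl-2H-chromen-6-yl)-7-(methoxymethoxy)spiro[chromane-4,2'-[1,3]dithiane] | COCOc1ccc2c(c1)O[C@H](c1ccc3c(c1)C=CC(C)(C)O3)CC21SCCCS1
F2 | step 8 | 2-{2-[2-fluoro-4-(methoxymethoxy)phenyl]-1,3-dithian-2-yl}ethanol | OCCC1(SCCCS1)c1ccc(OCOC)cc1F
F3 | step 8 | {2-[2-fluoro-4-(methoxymethoxy)phenyl]-1,3-dithian-2-yl}acetaldehyde | O=CCC1(SCCCS1)c1ccc(OCOC)cc1F
F4 | step 8 | (2,2-dimethyl-2H-chromen-6-yl)magnesium bromide | Br[Mg]c1ccc2c(c1)C=CC(C)(C)O2
F5 | step 8 | racemic 1-(2,2-dimethyl-2H-chromen-6-yl)-2-{2-[2-fluoro-4-(methoxymethoxy)phenyl]-1,3-dithian-2-yl}ethanol | OC(c1ccc2c(c1)C=CC(C)(C)O2)CC1(SCCCS1)c1ccc(OCOC)cc1F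
F6 | step 8 | 1-(2,2-dimethyl-2H-chromen-6-yl)-2-{2-[2-fluoro-4-(methoxymethoxy)phenyl]-1,3-dithian-2-yl}ethanone | O=C(c1ccc2c(c1)C=CC(C)(C)O2)CC1(SCCCS1)c1ccc(OCOC)cc1F
F7 | step 11 | (S)-2-(2,2-dimethyl-2H-chromen-6-yl)-8-(3-methylbut-2-en-1-yl)-7-[(trimethylsilyl)oxy]chroman-4-one | CC(C)=CCc1c(O[Si](C)(C)C)ccc2c1O[C@H](c1ccc3c(c1)C=CC(C)(C)O3)CC2=O
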